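**Retrosynthetic overview**
- C4–O and C5–O are made last, by syn-dihydroxylation of an (E)-allylic alcohol; the C3 carbinol comes from catalyst-controlled reduction of a β-acyloxy enone.
- The ester C–O bond joins the acyl chloride of 14-methylpentadecanoic acid (fragment 3) to a β-hydroxy enone. The C1–C2 bond and the C1 stereocentre come from a new copper-catalysed chelation aldol of the bis-oxazole aldehyde (fragment 1) with the silyl dienol ether of (E)-pent-3-en-2-one (fragment 2).
- Fragment 1: the ring A C2–CH2 bond is made by C2–H zincation of oxazole-4-carbaldehyde and palladium-catalysed Negishi coupling with 5-(chloromethyl)oxazole.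
- Fragment 3: copper-catalysed alkyl–alkyl coupling (C5 + C7), cross-metathesis with hex-5-enoic acid, hydrogenation.
- Rings: neither oxazole is built. Ring A (2,4-disubstituted) and ring B (5-substituted) are bought as monocyclic oxazoles and joined first, before any stereocentre is set.

Assumption: species that exist only bound to a catalyst (organopalladium, ruthenium carbene, osmate ester, N-acylpyridinium, Vilsmeier species) are not numbered; every other compound formed in a flask is.

**Route**

Step 1
Reactants: 1 1-bromo-3-methylbutane; 2 7-bromohept-1-ene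
Product: 4 10-methylundec-1-ene, via (3-methylbutyl)magnesium bromide 3 (not isolated)
Conditions: 1, Mg turnings, THF, 40 °C; then 2, Li2CuCl4 (3 mol%), THF/NMP, 0 °C to rt
Reagents that add atoms: none
Why: The primary alkyl Grignard reagent couples with the primary alkyl bromide under Kochi-type copper catalysis faster than it touches the terminal alkene, giving the iso-branched C12 chain with no stereocentre involved.

Step 2
Reactants: 4 10-methylundec-1-ene; 5 hex-5-enoic acid
Product: 6 14-methylpentadec-5-enoic acid (E/Z mixture)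
Conditions: 5 (3 equiv), second-generation Grubbs catalyst RuCl2(=CHPh)(H2IMes)(PCy3) (2 mol%), 1,4-benzoquinone (10 mol%), CH2Cl2, 40 °C
Reagents that add atoms: none
Why: Olefin cross-metathesis of two unhindered terminal alkenes is driven by loss of ethene, excess cheap acid 5 pushes the statistical mixture to the cross product, benzoquinone suppresses Ru–H alkene migration, and the E/Z ratio is irrelevant because the alkene is hydrogenated next.

Step 3
Reactants: 6 14-methylpentadec-5-enoic acid
Product: 7 14-methylpentadecanoic acid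
Conditions: H2 (1 atm), 10% Pd/C, EtOAc, rt
Reagents that add atoms: none
Why: Heterogeneous catalytic hydrogenation saturates the isolated disubstituted alkene without affecting the carboxylic acid.

Step 4
Reactants: 7 14-methylpentadecanoic acid
Product: 8 14-methylpentadecanoyl chloride
Conditions: (COCl)2 (1.5 equiv), DMF (cat.), CH2Cl2, 0 °C to rt; evaporate, use crude
Reagents that add atoms: oxalyl chloride, ClC(=O)C(=O)Cl
Why: DMF-catalysed (Vilsmeier-type) chlorination with oxalyl chloride gives the acyl chloride with only gaseous by-products, so the crude chloride can be used directly.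

Step 5
Reactants: 9 (1,3-oxazol-5-yl)methanol
Product: 10 5-(chloromethyl)-1,3-oxazole
Conditions: SOCl2 (1.2 equiv), CH2Cl2, 0 °C to rt; evaporate, use at once as a THF solution
Reagents that add atoms: thionyl chloride, O=S(Cl)Cl
Why: Thionyl chloride converts the primary heterobenzylic alcohol into the chloride through a chlorosulfite ester (deoxychlorination) and leaves the weakly basic oxazole ring intact.

Step 6
Reactants: 11 1,3-oxazole-4-carbaldehyde; 10 5-(chloromethyl)-1,3-oxazole
Product: 13 2-(1,3-oxazol-5-ylmethyl)-1,3-oxazole-4-carbaldehyde, via (4-formyloxazol-2-yl)zinc chloride 12 (not isolated)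
Conditions: 11, TMPZnCl·LiCl (1.1 equiv), THF, 0 to 25 °C, 1 h; then 10 (1.2 equiv), Pd(OAc)2 (2 mol%), SPhos (4 mol%), THF, 25 to 50 °C
Reagents that add atoms: none
Why: The hindered zinc amide removes the most acidic ring proton (C2–H of ring A, further acidified by the 4-formyl group) while tolerating the aldehyde, and the heteroarylzinc chloride then undergoes Negishi cross-coupling with the benzylic-type chloride (oxidative addition to zerovalent palladium, transmetalation, reductive elimination) to forge the ring A C2–CH2 bond.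

Step 7
Reactants: 14 (E)-pent-3-en-2-one
Product: 16 (E)-2-(trimethylsilyloxy)penta-1,3-diene, via lithium (E)-penta-1,3-dien-2-olate 15 (not isolated)
Conditions: LiN(i-Pr)2 (1.05 equiv), THF, −78 °C; then Me3SiCl (1.2 equiv), −78 °C to rt; distil
Reagents that add atoms: chlorotrimethylsilane, C[Si](C)(C)Cl
Why: Kinetic deprotonation of the enone at the α′-methyl group gives the cross-conjugated lithium dienolate, which is silylated on oxygen with retention of the (E)-propenyl geometry (silyl enol ether formation).

Step 8
Reactants: 13 2-(1,3-oxazol-5-ylmethyl)-1,3-oxazole-4-carbaldehyde; 16 (E)-2-(trimethylsilyloxy)penta-1,3-diene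
Product: 18 (1R,4E)-1-hydroxy-1-[2-(1,3-oxazol-5-ylmethyl)-1,3-oxazol-4-yl]hex-4-en-3-one, via trimethylsilyl ether of the aldol 17 (not isolated)
Conditions: 16 (1.5 equiv), [Cu((R,R)-Ph-pybox)](SbF6)2 (10 mol%), CH2Cl2, −78 °C; then 1 M HCl, THF, 0 °C, 15 min
Reagents that add atoms: none
Why: Proposed new method: an enantioselective Mukaiyama aldol in which a 1,3-azole-4-carbaldehyde acts as a two-point-binding electrophile for a C2-symmetric divalent copper Lewis acid – 13 is expected to chelate [Cu((R,R)-Ph-pybox)]2+ through N3 of ring A and the formyl oxygen (five-membered chelate, as the ether and carbonyl oxygens of (benzyloxy)acetaldehyde do), which locks the C4–CHO rotamer and lets one ligand phenyl group block the Si face, so the CH2 terminus of silyl dienol ether 16 adds through an open transition state to the Re face, forming the C1–C2 bond and the (R)-carbinol, with silyl transfer to the copper aldolate turning the catalyst over; the closest known reaction type is the copper–pybox-catalysed Mukaiyama aldol of chelating aldehydes such as (benzyloxy)acetaldehyde, pyruvates and pyridine N-oxide carbaldehydes, which has not been shown for azole carbaldehydes or for cross-conjugated silyl dienol ethers.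

Step 9
Reactants: 18 (1R,4E)-1-hydroxy-1-[2-(1,3-oxazol-5-ylmethyl)-1,3-oxazol-4-yl]hex-4-en-3-one; 8 14-methylpentadecanoyl chloride
Product: 19 (1R,4E)-3-oxo-1-[2-(1,3-oxazol-5-ylmethyl)-1,3-oxazol-4-yl]hex-4-en-1-yl 14-methylpentadecanoate
Conditions: 8 (1.3 equiv), pyridine (3 equiv), DMAP (5 mol%), CH2Cl2, −20 to 0 °C
Reagents that add atoms: none
Why: Pyridine/DMAP acylation (nucleophilic catalysis through an N-acylpyridinium ion) esterifies the secondary alcohol without breaking the C1–O bond, so the (R) configuration is retained, and the low temperature and weak base keep E1cB loss of the β-acyloxy group in check.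

Step 10
Reactants: 19 (1R,4E)-3-oxo-1-[2-(1,3-oxazol-5-ylmethyl)-1,3-oxazol-4-yl]hex-4-en-1-yl 14-methylpentadecanoate
Product: 21 (1R,3S,4E)-3-hydroxy-1-[2-(1,3-oxazol-5-ylmethyl)-1,3-oxazol-4-yl]hex-4-en-1-yl 14-methylpentadecanoate, via O-catecholboryl ether of the allylic alcohol 20 (not isolated)
Conditions: (R)-2-methyl-CBS-oxazaborolidine (20 mol%), catecholborane (1.5 equiv), toluene, −78 °C; then pH 7 phosphate buffer, 0 °C
Reagents that add atoms: none
Why: In this Corey–Bakshi–Shibata reduction the (E)-propenyl group is the large and the CH2 group the small ketone substituent, so the (R)-oxazaborolidine delivers hydride 1,2 to the Re face of the C3 carbonyl and sets the (3S) carbinol, syn to the C1 ester, under catalyst control.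

Step 11
Reactants: 21 (1R,3S,4E)-3-hydroxy-1-[2-(1,3-oxazol-5-ylmethyl)-1,3-oxazol-4-yl]hex-4-en-1-yl 14-methylpentadecanoate
Product: 22 (1R,3S,4R,5S)-3,4,5-trihydroxy-1-[2-(1,3-oxazol-5-ylmethyl)-1,3-oxazol-4-yl]hexyl 14-methylpentadecanoate (target)
Conditions: OsO4 (2 mol%), (DHQ)2PHAL (5 mol%), N-methylmorpholine N-oxide (1.5 equiv), acetone/H2O 10:1, 0 °C
Reagents that add atoms: N-methylmorpholine N-oxide, C[N+]1([O-])CCOCC1; water, O
Why: Osmium-catalysed syn-dihydroxylation (Upjohn conditions with a Sharpless ligand) of the (E)-alkene gives the 4,5-syn diol, and attack anti to the allylic C3 hydroxyl (Kishi's empirical rule) is reinforced by the face preference of the dihydroquinine ligand, setting (4R,5S) in a neutral medium that avoids acyl migration.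

**Compound list**
1 | 1-bromo-3-methylbutane | CC(C)CCBr | starting material
2 | 7-bromohept-1-ene | C=CCCCCCBr | starting material
3 | (3-methylbutyl)magnesium bromide | CC(C)CC[Mg]Br | intermediate
4 | 10-methylundec-1-ene | CC(C)CCCCCCCC=C | intermediate
5 | hex-5-enoic acid | C=CCCCC(=O)O | starting material
6 | 14-methylpentadec-5-enoic acid (E/Z mixture) | CC(C)CCCCCCCC=CCCCC(=O)O | intermediate
7 | 14-methylpentadecanoic acid | CC(C)CCCCCCCCCCCCC(=O)O | intermediate
8 | 14-methylpentadecanoyl chloride | CC(C)CCCCCCCCCCCCC(=O)Cl | intermediate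
9 | (1,3-oxazol-5-yl)methanol | OCc1cnco1 | starting material
10 | 5-(chloromethyl)-1,3-oxazole | ClCc1cnco1 | intermediate
11 | 1,3-oxazole-4-carbaldehyde | O=Cc1cocn1 | starting material
12 | (4-formyl-1,3-oxazol-2-yl)zinc chloride (as its LiCl complex) | O=Cc1coc([Zn]Cl)n1 | intermediate
13 | 2-(1,3-oxazol-5-ylmethyl)-1,3-oxazole-4-carbaldehyde (ring A carries CHO, ring B is the 5-substituted oxazole) | O=Cc1coc(Cc2cnco2)n1 | intermediate
14 | (E)-pent-3-en-2-one | C/C=C/C(C)=O | starting material
15 | lithium (E)-penta-1,3-dien-2-olate | [Li]OC(=C)/C=C/C | intermediate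
16 | (E)-2-(trimethylsilyloxy)penta-1,3-diene | C=C(O[Si](C)(C)C)/C=C/C | intermediate
17 | (1R,4E)-1-[2-(1,3-oxazol-5-ylmethyl)-1,3-oxazol-4-yl]-1-(trimethylsilyloxy)hex-4-en-3-one | C[Si](C)(C)O[C@H](CC(=O)/C=C/C)c1coc(Cc2cnco2)n1 | intermediate
18 | (1R,4E)-1-hydroxy-1-[2-(1,3-oxazol-5-ylmethyl)-1,3-oxazol-4-yl]hex-4-en-3-one | O[C@H](CC(=O)/C=C/C)c1coc(Cc2cnco2)n1 | intermediate
19 | (1R,4E)-3-oxo-1-[2-(1,3-oxazol-5-ylmethyl)-1,3-oxazol-4-yl]hex-4-en-1-yl 14-methylpentadecanoate | CC(C)CCCCCCCCCCCCC(=O)O[C@H](CC(=O)/C=C/C)c1coc(Cc2cnco2)n1 | intermediate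
20 | (1R,3S,4E)-3-(1,3,2-benzodioxaborol-2-yloxy)-1-[2-(1,3-oxazol-5-ylmethyl)-1,3-oxazol-4-yl]hex-4-en-1-yl 14-methylpentadecanoate | CC(C)CCCCCCCCCCCCC(=O)O[C@H](C[C@H](OB1Oc2ccccc2O1)/C=C/C)c1coc(Cc2cnco2)n1 | intermediate
21 | (1R,3S,4E)-3-hydroxy-1-[2-(1,3-oxazol-5-ylmethyl)-1,3-oxazol-4-yl]hex-4-en-1-yl 14-methylpentadecanoate | CC(C)CCCCCCCCCCCCC(=O)O[C@H](C[C@H](O)/C=C/C)c1coc(Cc2cnco2)n1 | intermediate
22 | (1R,3S,4R,5S)-3,4,5-trihydroxy-1-[2-(1,3-oxazol-5-ylmethyl)-1,3-oxazol-4-yl]hexyl 14-methylpentadecanoate | CC(C)CCCCCCCCCCCCC(=O)O[C@H](C[C@H](O)[C@H](O)[C@H](C)O)c1coc(Cc2cnco2)n1 | target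

**Step count and risks**

Total step count: 11. Longest linear sequence: 7 steps (1, 2, 3, 4, 9, 10, 11). The other branches are 5, 6, 8–11 (six steps) and 7, 8–11 (five steps).

Three steps most likely to fail:

Step 8 (the proposed new aldol). Risks are binding of the copper centre by N3 of ring B or by the product (low turnover), low or reversed facial selectivity, and cyclisation of 18 to a tetrahydropyranone on acid work-up. The C1 configuration must be checked by Mosher ester analysis; the ligand antipode is equally available. The fallback uses only known chemistry, sets out from 13 and the lithium dienolate 15 (made as in step 7) and returns at 21. Aldehyde 13 is added to 15 in THF at −78 °C to give the lithium aldolate F1, which is quenched with aqueous NH4Cl to the racemic aldol F2. F2 is acylated with 8 as in step 9 to the racemic ester F3. Reduction as in step 10 then fixes C3 as (S) in both enantiomers, so the borate 20 forms together with the O-catecholboryl ether of the (1S,3S)-isomer F4. Hydrolysis gives 21 and the (1S,3S)-allylic alcohol F5, which are diastereomers and are separated by chromatography; the route continues from 21 at half the material throughput.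

Step 6 (zincation and Negishi coupling on the free aldehyde). Risks are attack on the unprotected formyl group, competing C5 metalation, and decomposition or N-alkylation by the labile chloride 10. The fallback sets out from 11 (with 10) and returns at 13. Aldehyde 11 is protected with HC(OEt)3, EtOH and catalytic TsOH as 4-(diethoxymethyl)-1,3-oxazole F6. F6 is joined to 10 by a palladium-catalysed direct C2–H benzylation without any organozinc (Pd(OAc)2, P(o-tol)3, Cs2CO3, 1,4-dioxane, 110 °C, concerted metalation–deprotonation) to give the coupled acetal 4-(diethoxymethyl)-2-(1,3-oxazol-5-ylmethyl)-1,3-oxazole F7. Hydrolysis of F7 with 1 M HCl in THF gives 13.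

Step 11 (dihydroxylation of the free allylic alcohol next to the ester). Risks are modest facial selectivity, migration of the acyl group from O1 to O3 in substrate or product, and over-oxidation. The fallback sets out from 21 and returns at 22. The C3 hydroxyl is silylated (Et3SiCl, imidazole, DMF, 0 °C) to the triethylsilyl ether F8, which blocks acyl migration and, as a bulky allylic ether, gives higher anti selectivity under Kishi's rule. Dihydroxylation under substrate control alone (OsO4 cat., N-methylmorpholine N-oxide, acetone/H2O) gives the silyl-protected diol F9. The silyl group is removed with HF·pyridine in THF at 0 °C to give 22.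

**Further compounds**
F1 | step 8 | lithium aldolate of racemic 18, lithium (4E)-3-oxo-1-[2-(1,3-oxazol-5-ylmethyl)-1,3-oxazol-4-yl]hex-4-en-1-olate | [Li]OC(CC(=O)/C=C/C)c1coc(Cc2cnco2)n1
F2 | step 8 | racemic (4E)-1-hydroxy-1-[2-(1,3-oxazol-5-ylmethyl)-1,3-oxazol-4-yl]hex-4-en-3-one | OC(CC(=O)/C=C/C)c1coc(Cc2cnco2)n1
F3 | step 8 | racemic (4E)-3-oxo-1-[2-(1,3-oxazol-5-ylmethyl)-1,3-oxazol-4-yl]hex-4-en-1-yl 14-methylpentadecanoate | CC(C)CCCCCCCCCCCCC(=O)OC(CC(=O)/C=C/C)c1coc(Cc2cnco2)n1
F4 | step 8 | (1S,3S,4E)-3-(1,3,2-benzodioxaborol-2-yloxy)-1-[2-(1,3-oxazol-5-ylmethyl)-1,3-oxazol-4-yl]hex-4-en-1-yl 14-methylpentadecanoate | CC(C)CCCCCCCCCCCCC(=O)O[C@@H](C[C@H](OB1Oc2ccccc2O1)/C=C/C)c1coc(Cc2cnco2)n1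
F5 | step 8 | (1S,3S,4E)-3-hydroxy-1-[2-(1,3-oxazol-5-ylmethyl)-1,3-oxazol-4-yl]hex-4-en-1-yl 14-methylpentadecanoate | CC(C)CCCCCCCCCCCCC(=O)O[C@@H](C[C@H](O)/C=C/C)c1coc(Cc2cnco2)n1
F6 | step 6 | 4-(diethoxymethyl)-1,3-oxazole | CCOC(OCC)c1cocn1
F7 | step 6 | 4-(diethoxymethyl)-2-(1,3-oxazol-5-ylmethyl)-1,3-oxazole | CCOC(OCC)c1coc(Cc2cnco2)n1
F8 | step 11 | (1R,3S,4E)-1-[2-(1,3-oxazol-5-ylmethyl)-1,3-oxazol-4-yl]-3-(triethylsilyloxy)hex-4-en-1-yl 14-methylpentadecanoate | CC(C)CCCCCCCCCCCCC(=O)O[C@H](C[C@H](O[Si](CC)(CC)CC)/C=C/C)c1coc(Cc2cnco2)n1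
F9 | step 11 | (1R,3S,4R,5S)-4,5-dihydroxy-1-[2-(1,3-oxazol-5-ylmethyl)-1,3-oxazol-4-yl]-3-(triethylsilyloxy)hexyl 14-methylpentadecanoate | CC(C)CCCCCCCCCCCCC(=O)O[C@H](C[C@H](O[Si](CC)(CC)CC)[C@H](O)[C@H](C)O)c1coc(Cc2cnco2)n1
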